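**Plan**

- Retrosynthesis: the two methyl esters and the O3 benzyl ether are end-game cuts. Ring B is then cut at C4'–C5' and at the ester C–O bond of its C1' carboxyl, which folds it back into a 3-acetyl-2-pyranone. Last, the aryl ether bond O–C2' (pyranone C4–O) is cut to a ring A phenol and dehydroacetic acid.
- Enabling feature: ring B carries its carboxyl on C1' between the ether carbon C2' and the hydroxyl carbon C6', with methyl on C4'. These eight carbons are those of dehydroacetic acid: C2 → carboxyl carbon, C3 → C1', C4 → C2', C5 → C3', C6 and its methyl → C4' and 4'-CH3, acetyl C=O → C6', acetyl CH3 → C5'.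
- Forward: ring A is bought as an arene (4-bromo-3,5-dimethoxybenzoic acid) and only decorated: Br → Cl at C4, ester at C1, formyl at C2, O3 methyl → benzyl, formyl → hydroxyl.
- The C2 phenol then displaces the 4-tosylate of dehydroacetic acid, and Mg(OMe)2 turns the pyranone into aromatic ring B, the only ring made on the route. Debenzylation and saponification finish.
- Stereochemistry: the target has no stereocentre, so nothing has to be set.

Key step: step 9

Remark: ring A is numbered from its carboxyl carbon C1 through the ether carbon C2, ring B likewise with primes; the only sp3 stereocentre on the route (the carbinol carbon of 14) is transient and racemic.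

**Route**

Step 1
Reactants: 1 4-bromo-3,5-dimethoxybenzoic acid
Product: 3 4-chloro-3,5-dimethoxybenzoic acid, via aryllithium carboxylate 2 (not isolated)
Conditions: n-BuLi (2.1 equiv), THF, −78 °C; C2Cl6, −78 °C to rt; aq. HCl
Reagents that add atoms: hexachloroethane, ClC(Cl)(Cl)C(Cl)(Cl)Cl
Why: Deprotonation of the acid and fast bromine–lithium exchange should give an aryllithium flanked by two methoxy groups that takes electrophilic chlorine from C2Cl6 at the same carbon, so the chlorine lands between the two oxygens with no regiochemical choice (halogen–metal exchange, then electrophilic chlorination).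

Step 2
Reactants: 3 4-chloro-3,5-dimethoxybenzoic acid
Product: 4 methyl 4-chloro-3,5-dimethoxybenzoate
Conditions: MeOH, H2SO4 (cat.), reflux
Reagents that add atoms: methanol, CO
Why: Fischer esterification of a benzoic acid with two free ortho positions should go to completion in excess methanol.

Step 3
Reactants: 4 methyl 4-chloro-3,5-dimethoxybenzoate
Product: 5 methyl 4-chloro-2-formyl-3,5-dimethoxybenzoate
Conditions: Cl2CHOMe, TiCl4, CH2Cl2, 0 °C to rt; H2O
Reagents that add atoms: dichloromethyl methyl ether, COC(Cl)Cl; water, O
Why: In this Rieche formylation the only free positions, C2 and C6, are equivalent and each is ortho to one methoxy group and para to the other, so a single aldehyde should enter and then deactivate the ring against a second.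

Step 4
Reactants: 5 methyl 4-chloro-2-formyl-3,5-dimethoxybenzoate
Product: 6 methyl 4-chloro-2-formyl-3-hydroxy-5-methoxybenzoate
Conditions: BCl3 (1.2 equiv), CH2Cl2, −78 to 0 °C; H2O
Reagents that add atoms: none
Why: BCl3 held in a six-membered chelate between the formyl oxygen and the ortho methoxy oxygen should cleave only the O3 methyl ether (chelation-controlled ortho-demethylation), because the O5 methyl ether and the ester have no carbonyl placed to chelate.

Step 5
Reactants: 6 methyl 4-chloro-2-formyl-3-hydroxy-5-methoxybenzoate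
Product: 7 methyl 3-(benzyloxy)-4-chloro-2-formyl-5-methoxybenzoate
Conditions: BnBr, K2CO3, DMF, 60 °C
Reagents that add atoms: benzyl bromide, BrCc1ccccc1
Why: Williamson etherification of the single, acidic phenol (ortho to formyl and chlorine) should be clean in a dipolar aprotic solvent.

Step 6
Reactants: 7 methyl 3-(benzyloxy)-4-chloro-2-formyl-5-methoxybenzoate
Product: 9 methyl 3-(benzyloxy)-4-chloro-2-hydroxy-5-methoxybenzoate, via aryl formate 8 (not isolated)
Conditions: mCPBA, CH2Cl2, rt; then K2CO3 (cat.), MeOH, 0 °C
Reagents that add atoms: 3-chloroperoxybenzoic acid (mCPBA), OOC(=O)c1cccc(Cl)c1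
Why: In this Baeyer–Villiger (Dakin-type) oxidation the aryl group, made electron-rich by the ortho benzyloxy and para methoxy groups, should migrate in preference to hydride, and the resulting formate is methanolysed to the C2 phenol.

Step 7
Reactants: 10 dehydroacetic acid (3-acetyl-4-hydroxy-6-methyl-2H-pyran-2-one)
Product: 11 3-acetyl-6-methyl-2-oxo-2H-pyran-4-yl 4-methylbenzenesulfonate
Conditions: TsCl, Et3N, CH2Cl2, 0 °C to rt
Reagents that add atoms: 4-methylbenzenesulfonyl chloride, Cc1ccc(S(=O)(=O)Cl)cc1
Why: The 4-hydroxyl is an acidic enol (a vinylogous carboxylic acid) and should be O-sulfonylated cleanly under amine base.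

Step 8
Reactants: 9 methyl 3-(benzyloxy)-4-chloro-2-hydroxy-5-methoxybenzoate; 11 3-acetyl-6-methyl-2-oxo-2H-pyran-4-yl 4-methylbenzenesulfonate
Product: 12 methyl 2-[(3-acetyl-6-methyl-2-oxo-2H-pyran-4-yl)oxy]-3-(benzyloxy)-4-chloro-5-methoxybenzoate
Conditions: K2CO3, MeCN, rt to 40 °C
Reagents that add atoms: none
Why: Pyranone C4 is the β-carbon of both the lactone and the acetyl carbonyl, so the phenoxide should add there and expel tosylate (addition–elimination at a vinylogous acyl sulfonate), forming the crowded aryl ether without a metal-mediated arene coupling.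

Step 9
Reactants: 12 methyl 2-[(3-acetyl-6-methyl-2-oxo-2H-pyran-4-yl)oxy]-3-(benzyloxy)-4-chloro-5-methoxybenzoate
Product: 15 methyl 3-(benzyloxy)-4-chloro-2-[3-hydroxy-2-(methoxycarbonyl)-5-methylphenoxy]-5-methoxybenzoate, via ring-opened diketo ester 13 (not isolated), via aldol carbinol 14 (not isolated)
Conditions: Mg(OMe)2 (4 equiv), MeOH, reflux; then 1 M HCl
Reagents that add atoms: Mg(OMe)2, CO[Mg]OC
Why: Magnesium-bound methoxide should add to the lactone carbonyl, which is chelated together with the acetyl carbonyl, and cleave the C2–O1 bond to give the methyl ester and methyl ketone of 13, whose push–pull C=C bond can change geometry through its dienolate. The magnesium enolate of the acetyl methyl group then adds to the freed methyl ketone, forming the C4'–C5' bond in carbinol 14, which loses water and tautomerises to phenol 15. The closest known chemistry is the base-induced opening and aldol reclosure of 3-acyl- and 6-acetonyl-2-pyranones to resorcinols and resorcylates, as in the conversion of dehydroacetic acid itself to orcinol. Ring B closes by a 6-(enolexo)-exo-trig aldol addition, a favoured mode. No stereocentre survives, since the racemic carbinol carbon of 14 becomes C4' of the arene. The step needs methoxide to attack the lactone carbonyl and not C4 (which would expel the aryloxide), and the aldol to run from the acetyl enolate to the methyl ketone and not the reverse; chelation delivers methoxide to C2, and the acetyl carbonyl, being a chelated and deactivated vinylogous ester carbonyl, leaves the unchelated ketone as the electrophile, which gives the 2,6-dioxygenated benzoate.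

Step 10
Reactants: 15 methyl 3-(benzyloxy)-4-chloro-2-[3-hydroxy-2-(methoxycarbonyl)-5-methylphenoxy]-5-methoxybenzoate
Product: 16 methyl 4-chloro-3-hydroxy-2-[3-hydroxy-2-(methoxycarbonyl)-5-methylphenoxy]-5-methoxybenzoate
Conditions: BCl3 (3 equiv), C6HMe5 (3 equiv), CH2Cl2, −78 °C; MeOH
Reagents that add atoms: none
Why: Lewis-acid debenzylation with pentamethylbenzene as benzyl cation trap should remove the benzyl ether at low temperature while sparing the aryl chloride (which hydrogenolysis would endanger), the O5 methyl ether (no ortho carbonyl) and both esters.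

Step 11
Reactants: 16 methyl 4-chloro-3-hydroxy-2-[3-hydroxy-2-(methoxycarbonyl)-5-methylphenoxy]-5-methoxybenzoate
Product: 17 2-(2-carboxy-3-hydroxy-5-methylphenoxy)-4-chloro-3-hydroxy-5-methoxybenzoic acid (target)
Conditions: KOH (excess), MeOH–H2O, 65 °C; then 1 M HCl, 0 °C
Reagents that add atoms: KOH, [K+].[OH-]
Why: Saponification of both methyl esters should proceed under forcing hydroxide, the diaryl ether being protected from Smiles-type migration because ring B is an electron-rich phenoxide, and cold acidification frees the diacid without decarboxylation.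

**Compound list**

1 | 4-bromo-3,5-dimethoxybenzoic acid | COc1cc(C(=O)O)cc(OC)c1Br | starting material
2 | lithium 4-lithio-3,5-dimethoxybenzoate | [Li+].[O-]C(=O)c1cc(OC)c([Li])c(OC)c1 | intermediate
3 | 4-chloro-3,5-dimethoxybenzoic acid | COc1cc(C(=O)O)cc(OC)c1Cl | intermediate
4 | methyl 4-chloro-3,5-dimethoxybenzoate | COC(=O)c1cc(OC)c(Cl)c(OC)c1 | intermediate
5 | methyl 4-chloro-2-formyl-3,5-dimethoxybenzoate | COC(=O)c1cc(OC)c(Cl)c(OC)c1C=O | intermediate
6 | methyl 4-chloro-2-formyl-3-hydroxy-5-methoxybenzoate | COC(=O)c1cc(OC)c(Cl)c(O)c1C=O | intermediate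
7 | methyl 3-(benzyloxy)-4-chloro-2-formyl-5-methoxybenzoate | COC(=O)c1cc(OC)c(Cl)c(OCc2ccccc2)c1C=O | intermediate
8 | methyl 3-(benzyloxy)-4-chloro-2-(formyloxy)-5-methoxybenzoate | COC(=O)c1cc(OC)c(Cl)c(OCc2ccccc2)c1OC=O | intermediate
9 | methyl 3-(benzyloxy)-4-chloro-2-hydroxy-5-methoxybenzoate | COC(=O)c1cc(OC)c(Cl)c(OCc2ccccc2)c1O | intermediate
10 | dehydroacetic acid (3-acetyl-4-hydroxy-6-methyl-2H-pyran-2-one) | CC(=O)C1=C(O)C=C(C)OC1=O | starting material
11 | 3-acetyl-6-methyl-2-oxo-2H-pyran-4-yl 4-methylbenzenesulfonate | CC(=O)C1=C(OS(=O)(=O)c2ccc(C)cc2)C=C(C)OC1=O | intermediate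
12 | methyl 2-[(3-acetyl-6-methyl-2-oxo-2H-pyran-4-yl)oxy]-3-(benzyloxy)-4-chloro-5-methoxybenzoate | CC(=O)C1=C(Oc2c(C(=O)OC)cc(OC)c(Cl)c2OCc2ccccc2)C=C(C)OC1=O | intermediate
13 | methyl 3-(benzyloxy)-4-chloro-5-methoxy-2-{[3-(methoxycarbonyl)-2,6-dioxohept-3-en-4-yl]oxy}benzoate (alkene geometry mobile) | COC(=O)C(C(C)=O)=C(CC(C)=O)Oc1c(C(=O)OC)cc(OC)c(Cl)c1OCc1ccccc1 | intermediate
14 | methyl 3-(benzyloxy)-4-chloro-2-{[5-hydroxy-2-(methoxycarbonyl)-5-methyl-3-oxocyclohex-1-en-1-yl]oxy}-5-methoxybenzoate (racemic) | COC(=O)C1=C(Oc2c(C(=O)OC)cc(OC)c(Cl)c2OCc2ccccc2)CC(C)(O)CC1=O | intermediate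
15 | methyl 3-(benzyloxy)-4-chloro-2-[3-hydroxy-2-(methoxycarbonyl)-5-methylphenoxy]-5-methoxybenzoate | COC(=O)c1cc(OC)c(Cl)c(OCc2ccccc2)c1Oc1cc(C)cc(O)c1C(=O)OC | intermediate
16 | methyl 4-chloro-3-hydroxy-2-[3-hydroxy-2-(methoxycarbonyl)-5-methylphenoxy]-5-methoxybenzoate | COC(=O)c1cc(OC)c(Cl)c(O)c1Oc1cc(C)cc(O)c1C(=O)OC | intermediate
17 | 2-(2-carboxy-3-hydroxy-5-methylphenoxy)-4-chloro-3-hydroxy-5-methoxybenzoic acid | COc1cc(C(=O)O)c(Oc2cc(C)cc(O)c2C(=O)O)c(O)c1Cl | target

**Step count and risks**

Total steps: 11. Longest linear sequence: 10 steps (steps 1–6 and 8–11); step 7 is a one-step side branch.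

Steps most likely to fail:

1. Step 9. Methoxide may add at pyranone C4 instead of the lactone carbonyl and expel the aryloxide, or the aldol may close in the opposite sense (methyl ketone enolate onto the acetyl carbonyl). The fallback brings ring B in ready-made; it sets out from 9 and comes back to the route at 16. Purchased methyl 2,6-dihydroxy-4-methylbenzoate (COC(=O)c1c(O)cc(C)cc1O) would be mono-benzylated (BnBr 1 equiv, K2CO3, acetone) to methyl 2-(benzyloxy)-6-hydroxy-4-methylbenzoate F1. Triflation (Tf2O, pyridine, CH2Cl2, 0 °C) would give methyl 2-(benzyloxy)-4-methyl-6-{[(trifluoromethyl)sulfonyl]oxy}benzoate F2. Palladium-catalysed diaryl ether coupling of F2 with 9 (Pd(OAc)2, t-BuXPhos, K3PO4, toluene, 100 °C; Buchwald–Hartwig type) should give methyl 3-(benzyloxy)-2-[3-(benzyloxy)-2-(methoxycarbonyl)-5-methylphenoxy]-4-chloro-5-methoxybenzoate F3. BCl3 and pentamethylbenzene as in step 10, in doubled amount, would then remove both benzyl ethers and deliver 16.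

2. Step 8. The hindered, hydrogen-bonded phenoxide of 9 may attack sulfur (sulfonyl transfer), or react so slowly that the tosylate hydrolyses. The fallback changes the leaving group to one with no second electrophilic site; it sets out from 10 and 9 and comes back at 12. Oxalyl chloride with catalytic DMF in CH2Cl2 (the enol-to-vinylogous-acid-chloride conversion known for 2-acyl-1,3-diones and 4-hydroxy-2-pyranones) should turn 10 into 3-acetyl-4-chloro-6-methyl-2H-pyran-2-one F4. F4 with 9 and K2CO3 in MeCN would give 12 by the same addition–elimination.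

3. Step 11. Hydroxide may fail to reach the doubly ortho-substituted ring B ester, and forcing conditions may cause decarboxylation of the 2,6-dioxygenated acid. The fallback removes the methyl groups by attack at the methyl carbon instead of the acyl carbon; it sets out from 16 and comes back at 17. LiI in refluxing ethyl acetate (SN2 dealkylation, insensitive to crowding at the carbonyl), then cold dilute HCl, should give 17 directly; no new compound is made.

**Further compounds**

F1 | step 9 | methyl 2-(benzyloxy)-6-hydroxy-4-methylbenzoate | COC(=O)c1c(O)cc(C)cc1OCc1ccccc1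
F2 | step 9 | methyl 2-(benzyloxy)-4-methyl-6-{[(trifluoromethyl)sulfonyl]oxy}benzoate | COC(=O)c1c(OCc2ccccc2)cc(C)cc1OS(=O)(=O)C(F)(F)F
F3 | step 9 | methyl 3-(benzyloxy)-2-[3-(benzyloxy)-2-(methoxycarbonyl)-5-methylphenoxy]-4-chloro-5-methoxybenzoate | COC(=O)c1cc(OC)c(Cl)c(OCc2ccccc2)c1Oc1cc(C)cc(OCc2ccccc2)c1C(=O)OC
F4 | step 8 | 3-acetyl-4-chloro-6-methyl-2H-pyran-2-one | CC(=O)C1=C(Cl)C=C(C)OC1=O
F0 | step 11 | none | none
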